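The chroman is cut at C4–C4a and O1–C2, removing the C2–C3–C4 unit whose two ends are CH2 groups. What remains of ring A is 2,6-dihydroxy-4-methoxybenzaldehyde, which has a mirror plane through C1 and C4: both hydroxyls and both free ring carbons are equivalent, so the 5-OMe/7-OH/8-CHO pattern cannot come out wrong. One boronic-acid-templated condensation of this phenol with 2-[4-methoxy-2-(methoxymethoxy)phenyl]prop-2-enal, followed in the same flask by six-electron oxa-electrocyclisation, forms both bonds and the pyran ring as a 3-aryl-2H-chromene. C3 is then set by iridium-catalysed asymmetric hydrogenation and the C3' prenyl group enters last by an ortho-Claisen shift.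

Key step: step 5

Remark: the single stereocentre C3 of the target is read as R, and 2-bromo-5-methoxyphenol, prop-2-yn-1-ol and 3-chloro-3-methylbut-1-yne are taken as commercial.

Step 1
Reactants: 1 2,4,6-trihydroxybenzaldehyde
Product: 2 2,6-dihydroxy-4-methoxybenzaldehyde
Conditions: Me2SO4 (1.0 equiv), K2CO3 (1.0 equiv), acetone, 0 °C to rt
Reagents that add atoms: dimethyl sulfate, COS(=O)(=O)OC
Why: Williamson-type O-methylation that should stop at the 4-hydroxyl, because this is the only hydroxyl not hydrogen-bonded to the formyl oxygen and, being para to the formyl group, the most acidic one, so one equivalent of base and reagent is consumed there first.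

Step 2
Reactants: 3 2-bromo-5-methoxyphenol
Product: 4 1-bromo-4-methoxy-2-(methoxymethoxy)benzene
Conditions: MOMCl, i-Pr2NEt, CH2Cl2, 0 °C to rt
Reagents that add atoms: chloromethyl methyl ether, COCCl
Why: routine methoxymethyl protection of a phenol (O-alkylation by an alpha-chloro ether), giving an ether that tolerates the organomagnesium step and every later neutral or basic step.

Step 3
Reactants: 4 1-bromo-4-methoxy-2-(methoxymethoxy)benzene; 5 prop-2-yn-1-ol
Product: 7 2-[4-methoxy-2-(methoxymethoxy)phenyl]prop-2-en-1-ol, via aryl Grignard reagent 6 (not isolated)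
Conditions: Mg, THF, 45 °C; then CuI (10 mol %), 5 (0.35 equiv), THF–toluene, 0 °C to 45 °C; aq NH4Cl
Reagents that add atoms: none
Why: Grignard formation followed by copper-catalysed, alkoxide-directed anti-carbomagnesiation of propargyl alcohol, in which one equivalent of 6 makes the magnesium alkoxide and a second delivers the aryl group to the internal alkyne carbon, so that protonation should give the 2-arylallyl alcohol.

Step 4
Reactants: 7 2-[4-methoxy-2-(methoxymethoxy)phenyl]prop-2-en-1-ol
Product: 8 2-[4-methoxy-2-(methoxymethoxy)phenyl]prop-2-enal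
Conditions: activated MnO2 (10 equiv), CH2Cl2, rt; filtered, BHT added, solvent exchanged to toluene and used at once
Reagents that add atoms: none
Why: allylic alcohol oxidation on MnO2 under neutral conditions, which leaves the methoxymethyl ether alone and gives the dimerisation-prone 2-arylacrolein as a dilute solution that is carried straight into step 5.

Step 5
Reactants: 2 2,6-dihydroxy-4-methoxybenzaldehyde; 8 2-[4-methoxy-2-(methoxymethoxy)phenyl]prop-2-enal
Product: 11 7-hydroxy-5-methoxy-3-[4-methoxy-2-(methoxymethoxy)phenyl]-2H-chromene-8-carbaldehyde, via benzodioxaborin 9 (not isolated), via ortho-quinone methide 10 (not isolated)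
Conditions: PhB(OH)2 (1.1 equiv), EtCO2H (0.3 equiv), toluene, reflux, Dean–Stark; 8 added slowly to 2 (1.2 equiv)
Reagents that add atoms: none
Why: Phenylboronic acid esterifies one of the two equivalent hydroxyls of 2 and its boron coordinates the carbonyl oxygen of 8, so that the free ring carbon next to that hydroxyl (C3 of 2, the future C4a) attacks the carbonyl carbon through a six-membered array and gives dioxaborin 9 (bond C4–C4a). On further heating 9 loses phenylboronic acid to give ortho-quinone methide 10, whose 1-oxatriene O1=C8a–C4a=C4–C3=C2 closes the pyran ring by a thermally allowed disrotatory six-electron oxa-electrocyclisation (bond O1–C2). The closest known reaction type is the boronic-acid-templated ortho-condensation of phenols with alpha,beta-unsaturated aldehydes to 2H-chromenes, a formal [3+3] annulation. No stereocentre is formed. Attack at the carbonyl carbon and not at the unsubstituted beta-CH2 of 8 is secured by the O–B tether, which can reach only C1 of the enal, and the position of ring fusion needs no control because the mirror plane of 2 makes either hydroxyl and either free carbon give the same product. Mono-annulation should follow from the slight excess of 2 and from the hydrogen bond that ties the one remaining hydroxyl of 11 to the formyl oxygen and slows its esterification.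

Step 6
Reactants: 11 7-hydroxy-5-methoxy-3-[4-methoxy-2-(methoxymethoxy)phenyl]-2H-chromene-8-carbaldehyde
Product: 12 8-formyl-5-methoxy-3-[4-methoxy-2-(methoxymethoxy)phenyl]-2H-chromen-7-yl 4-methylbenzenesulfonate
Conditions: TsCl, Et3N, DMAP (cat.), CH2Cl2, 0 °C to rt
Reagents that add atoms: 4-methylbenzenesulfonyl chloride, Cc1ccc(S(=O)(=O)Cl)cc1
Why: O-sulfonylation of the only free hydroxyl, which removes the chelating salicylaldehyde-type phenol before the hydrogenation and ensures that the 2'-hydroxyl freed in step 8 is the only phenol present when the ether of step 9 is made.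

Step 7
Reactants: 12 8-formyl-5-methoxy-3-[4-methoxy-2-(methoxymethoxy)phenyl]-2H-chromen-7-yl 4-methylbenzenesulfonate
Product: 13 (3R)-8-formyl-5-methoxy-3-[4-methoxy-2-(methoxymethoxy)phenyl]-3,4-dihydro-2H-chromen-7-yl 4-methylbenzenesulfonate
Conditions: H2 (50 bar), [Ir(cod)(L)]BArF (2 mol %), CH2Cl2, rt; L = (S)-4-tert-butyl-2-[2-(diphenylphosphino)phenyl]-4,5-dihydrooxazole or its antipode, BArF = B[3,5-(CF3)2C6H3]4
Reagents that add atoms: none
Why: iridium–P,N-catalysed asymmetric hydrogenation of a trisubstituted aryl alkene, a known reaction of 3-aryl-2H-chromenes, in which C3 is set by catalyst control of the face of the C3=C4 bond that receives hydrogen, the ligand antipode that leads to 3R being fixed in a pilot run with chiral HPLC analysis.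

Step 8
Reactants: 13 (3R)-8-formyl-5-methoxy-3-[4-methoxy-2-(methoxymethoxy)phenyl]-3,4-dihydro-2H-chromen-7-yl 4-methylbenzenesulfonate
Product: 14 (3R)-8-formyl-3-(2-hydroxy-4-methoxyphenyl)-5-methoxy-3,4-dihydro-2H-chromen-7-yl 4-methylbenzenesulfonate
Conditions: HCl (3 M), MeOH–THF, 45 °C; then H2O
Reagents that add atoms: none
Why: acid-catalysed acetal exchange removes the methoxymethyl group as dimethoxymethane, while the aryl sulfonate, the methyl ethers and the non-acidic stereocentre C3 are inert and any dimethyl acetal of the aldehyde reverts on aqueous work-up.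

Step 9
Reactants: 14 (3R)-8-formyl-3-(2-hydroxy-4-methoxyphenyl)-5-methoxy-3,4-dihydro-2H-chromen-7-yl 4-methylbenzenesulfonate; 15 3-chloro-3-methylbut-1-yne
Product: 16 (3R)-8-formyl-5-methoxy-3-{4-methoxy-2-[(2-methylbut-3-yn-2-yl)oxy]phenyl}-3,4-dihydro-2H-chromen-7-yl 4-methylbenzenesulfonate
Conditions: 15 (2 equiv), DBU (2.5 equiv), CuCl2·2H2O (1 mol %), MeCN, 0 °C
Reagents that add atoms: none
Why: copper-catalysed O-alkylation of a phenol with a tertiary propargylic chloride (ionisation of the copper acetylide and capture by the phenoxide), a standard way to aryl 1,1-dimethylpropargyl ethers that here meets a single free hydroxyl.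

Step 10
Reactants: 16 (3R)-8-formyl-5-methoxy-3-{4-methoxy-2-[(2-methylbut-3-yn-2-yl)oxy]phenyl}-3,4-dihydro-2H-chromen-7-yl 4-methylbenzenesulfonate
Product: 17 (3R)-8-formyl-5-methoxy-3-{4-methoxy-2-[(2-methylbut-3-en-2-yl)oxy]phenyl}-3,4-dihydro-2H-chromen-7-yl 4-methylbenzenesulfonate
Conditions: H2 (1 atm), Pd/CaCO3–Pb(OAc)2 (5 wt % Pd), quinoline, EtOAc, rt
Reagents that add atoms: none
Why: Lindlar semi-hydrogenation of a terminal alkyne on poisoned palladium, which should stop at the alkene and leave the aryl aldehyde and the aryl sulfonate untouched.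

Step 11
Reactants: 17 (3R)-8-formyl-5-methoxy-3-{4-methoxy-2-[(2-methylbut-3-en-2-yl)oxy]phenyl}-3,4-dihydro-2H-chromen-7-yl 4-methylbenzenesulfonate
Product: 19 (3R)-8-formyl-3-[2-hydroxy-4-methoxy-3-(3-methylbut-2-en-1-yl)phenyl]-5-methoxy-3,4-dihydro-2H-chromen-7-yl 4-methylbenzenesulfonate, via cyclohexadienone 18 (not isolated)
Conditions: PhNEt2, 130 °C
Reagents that add atoms: none
Why: aromatic Claisen rearrangement, a [3,3] shift from O2' to the only free ortho carbon C3' (C1' is blocked) that turns the 1,1-dimethylallyl ether into the linear prenyl group, followed by tautomerisation of dienone 18, the basic solvent preventing acid-induced cyclisation of the ortho-prenylphenol.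

Step 12
Reactants: 19 (3R)-8-formyl-3-[2-hydroxy-4-methoxy-3-(3-methylbut-2-en-1-yl)phenyl]-5-methoxy-3,4-dihydro-2H-chromen-7-yl 4-methylbenzenesulfonate
Product: 20 (3R)-7-hydroxy-3-[2-hydroxy-4-methoxy-3-(3-methylbut-2-en-1-yl)phenyl]-5-methoxy-3,4-dihydro-2H-chromene-8-carbaldehyde
Conditions: KOH (3 equiv), MeOH–H2O, 50 °C; aq NH4Cl
Reagents that add atoms: none
Why: hydroxide cleavage of an aryl sulfonate at sulfur, made easy by the ortho-formyl group that stabilises the departing phenoxide, under conditions that the non-enolisable aldehyde, the prenyl group and the stereocentre C3 should tolerate.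

Compound list
1 | 2,4,6-trihydroxybenzaldehyde | O=Cc1c(O)cc(O)cc1O | starting material
2 | 2,6-dihydroxy-4-methoxybenzaldehyde | COc1cc(O)c(C=O)c(O)c1 | intermediate
3 | 2-bromo-5-methoxyphenol | COc1ccc(Br)c(O)c1 | starting material
4 | 1-bromo-4-methoxy-2-(methoxymethoxy)benzene | COCOc1cc(OC)ccc1Br | intermediate
5 | prop-2-yn-1-ol | C#CCO | starting material
6 | [4-methoxy-2-(methoxymethoxy)phenyl]magnesium bromide | COCOc1cc(OC)ccc1[Mg]Br | intermediate
7 | 2-[4-methoxy-2-(methoxymethoxy)phenyl]prop-2-en-1-ol | C=C(CO)c1ccc(OC)cc1OCOC | intermediate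
8 | 2-[4-methoxy-2-(methoxymethoxy)phenyl]prop-2-enal | C=C(C=O)c1ccc(OC)cc1OCOC | intermediate
9 | 7-hydroxy-5-methoxy-4-{1-[4-methoxy-2-(methoxymethoxy)phenyl]ethenyl}-2-phenyl-4H-1,3,2-benzodioxaborinine-8-carbaldehyde | C=C(c1ccc(OC)cc1OCOC)C1OB(c2ccccc2)Oc2c(C=O)c(O)cc(OC)c21 | intermediate
10 | 2-hydroxy-4-methoxy-5-{2-[4-methoxy-2-(methoxymethoxy)phenyl]prop-2-en-1-ylidene}-6-oxocyclohexa-1,3-diene-1-carbaldehyde | C=C(C=C1C(OC)=CC(O)=C(C=O)C1=O)c1ccc(OC)cc1OCOC | intermediate
11 | 7-hydroxy-5-methoxy-3-[4-methoxy-2-(methoxymethoxy)phenyl]-2H-chromene-8-carbaldehyde | COc1ccc(C2=Cc3c(OC)cc(O)c(C=O)c3OC2)c(OCOC)c1 | intermediate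
12 | 8-formyl-5-methoxy-3-[4-methoxy-2-(methoxymethoxy)phenyl]-2H-chromen-7-yl 4-methylbenzenesulfonate | COc1ccc(C2=Cc3c(OC)cc(OS(=O)(=O)c4ccc(C)cc4)c(C=O)c3OC2)c(OCOC)c1 | intermediate
13 | (3R)-8-formyl-5-methoxy-3-[4-methoxy-2-(methoxymethoxy)phenyl]-3,4-dihydro-2H-chromen-7-yl 4-methylbenzenesulfonate | COc1ccc([C@@H]2COc3c(C=O)c(OS(=O)(=O)c4ccc(C)cc4)cc(OC)c3C2)c(OCOC)c1 | intermediate
14 | (3R)-8-formyl-3-(2-hydroxy-4-methoxyphenyl)-5-methoxy-3,4-dihydro-2H-chromen-7-yl 4-methylbenzenesulfonate | COc1ccc([C@@H]2COc3c(C=O)c(OS(=O)(=O)c4ccc(C)cc4)cc(OC)c3C2)c(O)c1 | intermediate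
15 | 3-chloro-3-methylbut-1-yne | C#CC(C)(C)Cl | starting material
16 | (3R)-8-formyl-5-methoxy-3-{4-methoxy-2-[(2-methylbut-3-yn-2-yl)oxy]phenyl}-3,4-dihydro-2H-chromen-7-yl 4-methylbenzenesulfonate | COc1ccc([C@@H]2COc3c(C=O)c(OS(=O)(=O)c4ccc(C)cc4)cc(OC)c3C2)c(OC(C)(C)C#C)c1 | intermediate
17 | (3R)-8-formyl-5-methoxy-3-{4-methoxy-2-[(2-methylbut-3-en-2-yl)oxy]phenyl}-3,4-dihydro-2H-chromen-7-yl 4-methylbenzenesulfonate | COc1ccc([C@@H]2COc3c(C=O)c(OS(=O)(=O)c4ccc(C)cc4)cc(OC)c3C2)c(OC(C)(C)C=C)c1 | intermediate
18 | (3R)-8-formyl-5-methoxy-3-[4-methoxy-5-(3-methylbut-2-en-1-yl)-6-oxocyclohexa-1,3-dien-1-yl]-3,4-dihydro-2H-chromen-7-yl 4-methylbenzenesulfonate (configuration at the ring carbon bearing the prenyl group not defined) | COC1=CC=C([C@@H]2COc3c(C=O)c(OS(=O)(=O)c4ccc(C)cc4)cc(OC)c3C2)C(=O)C1CC=C(C)C | intermediate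
19 | (3R)-8-formyl-3-[2-hydroxy-4-methoxy-3-(3-methylbut-2-en-1-yl)phenyl]-5-methoxy-3,4-dihydro-2H-chromen-7-yl 4-methylbenzenesulfonate | COc1ccc([C@@H]2COc3c(C=O)c(OS(=O)(=O)c4ccc(C)cc4)cc(OC)c3C2)c(O)c1CC=C(C)C | intermediate
20 | (3R)-7-hydroxy-3-[2-hydroxy-4-methoxy-3-(3-methylbut-2-en-1-yl)phenyl]-5-methoxy-3,4-dihydro-2H-chromene-8-carbaldehyde | COc1ccc([C@@H]2COc3c(C=O)c(O)cc(OC)c3C2)c(O)c1CC=C(C)C | target

Total step count: 12.
Longest linear sequence: 11 steps (3 to 20 through steps 2 to 12); step 1 is the one-step side branch that supplies 2.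

Steps most likely to fail

Step 5. Polymerisation of enal 8 at reflux, or internal coordination of the boron by the formyl oxygen of 2, may outrun the templated C–C bond formation, so that the phenol is recovered and the enal is lost. The fallback sets out from 2 and 8 and runs the union in the conjugate sense on purpose. With pyrrolidine and PhCO2H (20 mol % each) in CH2Cl2 at rt the iminium ion of 8 should be attacked at its free CH2 by C3 of 2, and the aldehyde so formed is trapped by the neighbouring hydroxyl as the lactol 2,7-dihydroxy-5-methoxy-3-[4-methoxy-2-(methoxymethoxy)phenyl]-3,4-dihydro-2H-chromene-8-carbaldehyde F1 (mixture of isomers). PPTS (10 mol %) in toluene at 90 °C over 4 Å sieves should dehydrate it to the conjugated enol ether 7-hydroxy-5-methoxy-3-[4-methoxy-2-(methoxymethoxy)phenyl]-4H-chromene-8-carbaldehyde F2. TsCl, Et3N and DMAP in CH2Cl2 then give 8-formyl-5-methoxy-3-[4-methoxy-2-(methoxymethoxy)phenyl]-4H-chromen-7-yl 4-methylbenzenesulfonate F3. Asymmetric hydrogenation of the C2=C3 bond of F3 with the chiral [Ir(cod)(L)]BArF catalyst of step 7 (H2, CH2Cl2) comes back to the route at 13. The same two ring bonds are formed, in the opposite order and without an electrocyclisation.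

Step 7. Facial discrimination at the C3=C4 bond may be weak, because the ortho-substituted aryl ring is twisted out of the alkene plane, or the double bond may migrate before it is reduced. The fallback sets out from 12 and replaces asymmetric catalysis by resolution. Hydrogenation with the achiral complex [Ir(cod)(PCy3)(py)]PF6 (H2, CH2Cl2, rt) should give racemic 8-formyl-5-methoxy-3-[4-methoxy-2-(methoxymethoxy)phenyl]-3,4-dihydro-2H-chromen-7-yl 4-methylbenzenesulfonate F4. Preparative chromatography on a chiral stationary phase (amylose tris(3,5-dimethylphenylcarbamate), supercritical CO2–MeOH) then separates 13, where the fallback rejoins the route, from (3S)-8-formyl-5-methoxy-3-[4-methoxy-2-(methoxymethoxy)phenyl]-3,4-dihydro-2H-chromen-7-yl 4-methylbenzenesulfonate F5, which is set aside.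

Step 3. The hindered, chelated aryl Grignard reagent may deprotonate the alkyne C–H instead of adding across the triple bond, so that only the protonated arene is returned. The fallback sets out from 4 and makes the aryl–vinyl bond by cross-coupling. Bromine–lithium exchange (n-BuLi, THF, −78 °C), B(Oi-Pr)3 and aqueous NH4Cl should give [4-methoxy-2-(methoxymethoxy)phenyl]boronic acid F6. Suzuki–Miyaura coupling of F6 with 2-bromoprop-2-en-1-ol (Pd(PPh3)4, Na2CO3, DME–H2O, 80 °C) comes back to the route at 7.

Further compounds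
F1 | step 5 | 2,7-dihydroxy-5-methoxy-3-[4-methoxy-2-(methoxymethoxy)phenyl]-3,4-dihydro-2H-chromene-8-carbaldehyde | COc1ccc(C2Cc3c(OC)cc(O)c(C=O)c3OC2O)c(OCOC)c1
F2 | step 5 | 7-hydroxy-5-methoxy-3-[4-methoxy-2-(methoxymethoxy)phenyl]-4H-chromene-8-carbaldehyde | COc1ccc(C2=COc3c(C=O)c(O)cc(OC)c3C2)c(OCOC)c1
F3 | step 5 | 8-formyl-5-methoxy-3-[4-methoxy-2-(methoxymethoxy)phenyl]-4H-chromen-7-yl 4-methylbenzenesulfonate | COc1ccc(C2=COc3c(C=O)c(OS(=O)(=O)c4ccc(C)cc4)cc(OC)c3C2)c(OCOC)c1
F4 | step 7 | racemic 8-formyl-5-methoxy-3-[4-methoxy-2-(methoxymethoxy)phenyl]-3,4-dihydro-2H-chromen-7-yl 4-methylbenzenesulfonate | COc1ccc(C2COc3c(C=O)c(OS(=O)(=O)c4ccc(C)cc4)cc(OC)c3C2)c(OCOC)c1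
F5 | step 7 | (3S)-8-formyl-5-methoxy-3-[4-methoxy-2-(methoxymethoxy)phenyl]-3,4-dihydro-2H-chromen-7-yl 4-methylbenzenesulfonate | COc1ccc([C@H]2COc3c(C=O)c(OS(=O)(=O)c4ccc(C)cc4)cc(OC)c3C2)c(OCOC)c1
F6 | step 3 | [4-methoxy-2-(methoxymethoxy)phenyl]boronic acid | COCOc1cc(OC)ccc1B(O)O
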